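## Retrosynthetic overview

1. Target 27 ⇐ triol 26 (oxidation) ⇐ ketone 24 (methyl addition). Rings A (oxepane) and B (cyclohexane) are closed last, in one bis-epoxide cascade, from Z-enol silane 22.
2. 22 ⇐ enone 21 ⇐ aldol union of ring C/D aldehyde 16 with diepoxy ketone 18, made by Shi epoxidation of geranylacetone 17 (metal-free key step).
3. 16 ⇐ Claisen rearrangement of allylic alcohol 14 (side-chain stereocentre by chirality transfer) ⇐ cis-fused enone 13.
4. 13 ⇐ ketyl–olefin closure of ring D (cyclopentane) onto cycloheptadienone 12 ⇐ one-carbon ring expansion of cyclohexenone 7 (ring C).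
5. 7 ⇐ organocatalytic radical conjugate addition to achiral dienone 5 (from 1 + 2). Ring order: C (six-, then seven-membered), D, then A and B together.

Assumption: (5E)-geranylacetone 17, acid 6 and the L-fructose-derived enantiomer of the Shi ketone are taken as commercially available.

Abbreviations used in names:
- Az = (3S,3aS,7R,8aS)-3-hydroxy-3,6,8,8-tetramethyl-1,2,3,3a,4,7,8,8a-octahydroazulen-7-yl; AzSi = its 3-O-trimethylsilyl ether.
- Ep = 2-[(2S,3S)-3-{2-[(2S)-3,3-dimethyloxiran-2-yl]ethyl}-3-methyloxiran-2-yl]ethyl.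
- Amine A = trans-2-(3,6-di-tert-butylcarbazol-9-yl)cyclohexan-1-amine, single enantiomer; the antipode that gives (5S)-7 is used.
- ent-Shi ketone = 1,2:4,5-di-O-isopropylidene-β-L-erythro-2,3-hexodiulo-2,6-pyranose.

## Route

Step 1
Reactants: 1 isobutyraldehyde, 2 ethyl vinyl ketone
Product: 4 2,4,4-trimethylcyclohex-2-en-1-one, via keto aldehyde 3 (not isolated)
Conditions: H2SO4 (cat.), neat, 45 °C; then PhMe, reflux (Dean–Stark)
Reagents that add atoms: none
Why: Acid-catalysed Michael addition of the enol of 1 to 2 and intramolecular aldol condensation (Robinson-type annulation) give the achiral enone, the quaternary carbon leaving only one cyclisation mode.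

Step 2
Reactants: 4 2,4,4-trimethylcyclohex-2-en-1-one
Product: 5 2,4,4-trimethylcyclohexa-2,5-dien-1-one
Conditions: DDQ (1.3 equiv), TsOH (cat.), 1,4-dioxane, reflux
Reagents that add atoms: none
Why: DDQ dehydrogenation of a 4,4-disubstituted cyclohexenone can only place the new double bond at C5–C6 and gives the achiral cross-conjugated dienone.

Step 3
Reactants: 5 2,4,4-trimethylcyclohexa-2,5-dien-1-one, 6 3-(2-methyl-1,3-dioxolan-2-yl)propanoic acid
Product: 7 (5S)-2,4,4-trimethyl-5-[2-(2-methyl-1,3-dioxolan-2-yl)ethyl]cyclohex-2-en-1-one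
Conditions: amine A·TFA (20 mol%), 4CzIPN (2 mol%), 2,6-lutidine (0.5 equiv), 6 (1.5 equiv), MeCN, 450 nm LEDs, 25 °C
Reagents that add atoms: none
Why: Proposed new method: amine A condenses with 5 to an iminium ion, photoexcited 4CzIPN oxidises the carboxylate of 6, loss of CO2 gives a nucleophilic primary alkyl radical that adds to the β-carbon of the unsubstituted (more electrophilic, less hindered) enone arm on the face left open by the carbazole wall, the carbazole relays an electron to the α-iminyl radical cation and hydrolysis releases (5S)-7, so the first stereocentre is set by the catalyst; the closest known reactions are enantioselective iminium-ion trapping of photogenerated radicals by cyclic enones and photoredox decarboxylative Giese additions, neither shown for a cross-conjugated dienone or an unstabilised primary radical.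

Step 4
Reactants: 7 (5S)-enone
Product: 8 (3S)-4,4,6-trimethyl-3-[2-(2-methyl-1,3-dioxolan-2-yl)ethyl]-1-(trimethylsilyloxy)cyclohexa-1,5-diene
Conditions: LDA, TMSCl, THF, −78 °C
Reagents that add atoms: chlorotrimethylsilane, C[Si](C)(C)Cl
Why: Kinetic deprotonation is possible only at C6 (C4 is quaternary) and O-silylation gives the cross-conjugated silyl dienol ether needed for a regiodefined ring expansion; C5 is not epimerisable.

Step 5
Reactants: 8 silyl dienol ether
Product: 9 (5S)-2,4,4-trimethyl-5-[2-(2-methyl-1,3-dioxolan-2-yl)ethyl]-1-(trimethylsilyloxy)bicyclo[4.1.0]hept-2-ene (cyclopropane anti to the C5 chain)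
Conditions: Et2Zn, CH2I2, CH2Cl2, 0 °C
Reagents that add atoms: diiodomethane, ICI
Why: Furukawa–Simmons–Smith cyclopropanation is chemoselective for the electron-rich silyl enol ether double bond and occurs anti to the C5 side chain (both new centres are destroyed in step 6).

Step 6
Reactants: 9 siloxycyclopropane
Product: 12 (5S)-2,4,4-trimethyl-5-(3-oxobutyl)cyclohepta-2,6-dien-1-one, via chloro ketone 10 (not isolated), via dienone ketal 11 (not isolated)
Conditions: FeCl3 (2.2 equiv), pyridine, DMF, 0 °C; NaOAc, MeOH, 65 °C; PPTS, acetone–H2O, 50 °C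
Reagents that add atoms: water, O
Why: Ito–Saegusa ring expansion: FeCl3 oxidises the siloxycyclopropane with cleavage of the internal bond to the β-chloro cycloheptenone, NaOAc eliminates HCl to the cyclohepta-2,6-dienone and mild acid then frees the methyl ketone, the C5 stereocentre not being involved.

Step 7
Reactants: 12 dienone ketone
Product: 13 (3S,3aS,8aS)-3-hydroxy-3,6,8,8-tetramethyl-2,3,3a,4,8,8a-hexahydroazulen-5(1H)-one
Conditions: SmI2 (2.5 equiv), t-BuOH (2 equiv), HMPA, THF, −78 °C
Reagents that add atoms: none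
Why: SmI2 ketyl–olefin (reductive keto–enone) 5-exo cyclisation onto the unsubstituted enone arm: the tether on C5 forces a cis ring fusion and the samarium-bound oxygen sits anti to the enone α-carbon, so OH ends cis to both ring-fusion hydrogens (3S,3aS) while the hindered α-methyl enone arm survives.

Step 8
Reactants: 13 bicyclic enone
Product: 14 (3S,3aS,5R,8aS)-3,6,8,8-tetramethyl-1,2,3,3a,4,5,8,8a-octahydroazulene-3,5-diol
Conditions: NaBH4, CeCl3·7H2O, MeOH, −78 °C
Reagents that add atoms: none
Why: Luche 1,2-reduction in which hydride attacks the convex face of the cis-fused bicycle (the face of the ring-fusion hydrogens), so the secondary hydroxyl is formed on the concave face (5R).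

Step 9
Reactants: 14 allylic alcohol
Product: 16 Az–CH2–CHO, via vinyl ether 15 (not isolated)
Conditions: butyl vinyl ether (solvent), Pd(OCOCF3)2 (5 mol%), 4,7-diphenyl-1,10-phenanthroline (5 mol%), Et3N, 75 °C; then xylene, 180 °C (sealed tube)
Reagents that add atoms: butyl vinyl ether, C=COCCCC
Why: Transfer vinylation of the secondary allylic alcohol (the tertiary alcohol is too hindered) and thermal Claisen rearrangement, a suprafacial [3,3] shift that transfers the C5–O configuration to the new C7–C bond (7R), moves the double bond to C5=C6 and releases the aldehyde.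

Step 10
Reactants: 17 (5E)-geranylacetone
Product: 18 (5S,6S,9S)-5,6:9,10-diepoxy-6,10-dimethylundecan-2-one (CH3CO–Ep)
Conditions: ent-Shi ketone (30 mol%), Oxone (2KHSO5·KHSO4·K2SO4), K2CO3, Bu4NHSO4, MeCN–DMM–aq. Na2B4O7 (pH 10.5), 0 °C
Reagents that add atoms: potassium peroxymonosulfate, [K+].OOS(=O)(=O)[O-]
Why: Shi epoxidation, the metal-free key step: the dioxirane of the chiral ketone epoxidises both electron-rich trisubstituted alkenes through a spiro transition state under catalyst control (S-configured C–O centres from the L-series ketone), the two independent events enriching the major diastereomer while the ketone is inert.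

Step 11
Reactants: 18 diepoxy ketone, 16 Az–CH2–CHO
Product: 19 Az–CH2–CH(OH)–CH2–CO–Ep (carbinol epimers)
Conditions: 18 (2.3 equiv), LDA (2.2 equiv), THF, −78 °C; then 16; AcOH
Reagents that add atoms: none
Why: Directed aldol addition of the kinetic (methyl-side) lithium enolate of 18 to aldehyde 16; excess enolate takes up the tertiary OH proton, the trisubstituted epoxides are inert at −78 °C and the new carbinol centre is removed in step 12.

Step 12
Reactants: 19 aldol adduct
Product: 21 (E)-Az–CH2–CH=CH–CO–Ep, via mesylate 20 (not isolated)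
Conditions: MsCl, Et3N, CH2Cl2, 0 → 23 °C
Reagents that add atoms: none
Why: Mesylation of the secondary β-hydroxy ketone and E1cB elimination give the (E)-enone; the tertiary alcohol and the epoxides do not react.

Step 13
Reactants: 21 enone
Product: 22 (Z)-Az–CH2–CH2–CH=C(OSiEt3)–Ep
Conditions: Et3SiH (1.5 equiv), RhCl(PPh3)3 (2 mol%), THF, 50 °C
Reagents that add atoms: triethylsilane, CC[SiH](CC)CC
Why: Rhodium-catalysed 1,4-hydrosilylation of the enone gives the regiodefined (Z)-silyl enol ether, which enolisation of the saturated ketone could not deliver; epoxides, the isolated alkene and the tertiary alcohol are inert.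

Step 14
Reactants: 22 (Z)-enol silane
Product: 24 (3S,5aS,6S,9aS)-6-[2-(AzSi)ethyl]-2,2,5a-trimethyl-3-(trimethylsilyloxy)octahydro-1-benzoxepin-7(2H)-one, via silyl ether 23 (not isolated)
Conditions: TMSOTf (2.5 equiv), 2,6-di-tert-butyl-4-methylpyridine (3 equiv), CH2Cl2, −78 °C; aq. NaHCO3
Reagents that add atoms: trimethylsilyl trifluoromethanesulfonate, C[Si](C)(C)OS(=O)(=O)C(F)(F)F
Why: Tandem oxa/carbacyclisation of a bis-epoxide terminated by an enol silane (McDonald type): TMSOTf activates the terminal epoxide, the internal epoxide oxygen opens it at the tertiary carbon to an epoxonium ion, and the enol silane opens that at its tertiary carbon with inversion through a chair, which closes rings A and B, fixes the trans ring fusion and places the epimerisable side chain equatorial, the tertiary OH being silylated in passing.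

Step 15
Reactants: 24 bis-silyl ketone
Product: 26 (3S,5aS,6S,7R,9aS)-6-[2-(Az)ethyl]-2,2,5a,7-tetramethyldecahydro-1-benzoxepine-3,7-diol, via bis-silyl carbinol 25 (not isolated)
Conditions: MeMgBr (5 equiv), CeCl3, THF, −78 → 0 °C; then 1 M HCl, THF, 0 °C
Reagents that add atoms: methylmagnesium bromide, C[Mg]Br
Why: Grignard (organocerium) 1,2-addition from the equatorial direction, axial attack being blocked by the 1,3-related axial angular methyl, gives the axial tertiary alcohol (7R), and the acid work-up removes both trimethylsilyl ethers.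

Step 16
Reactants: 26 triol
Product: 27 (5aS,6S,7R,9aS)-7-hydroxy-6-[2-(Az)ethyl]-2,2,5a,7-tetramethyloctahydro-1-benzoxepin-3(2H)-one (target)
Conditions: Dess–Martin periodinane (1.5 equiv), NaHCO3, CH2Cl2, 0 °C
Reagents that add atoms: none
Why: Dess–Martin oxidation converts the only secondary alcohol into the oxepanone, the two tertiary alcohols and the alkene being untouched.

## Compound list

1 | isobutyraldehyde | CC(C)C=O | starting material
2 | ethyl vinyl ketone (pent-1-en-3-one) | CCC(=O)C=C | starting material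
3 | 2,2-dimethyl-5-oxoheptanal | CCC(=O)CCC(C)(C)C=O | intermediate (not isolated)
4 | 2,4,4-trimethylcyclohex-2-en-1-one | CC1=CC(C)(C)CCC1=O | intermediate
5 | 2,4,4-trimethylcyclohexa-2,5-dien-1-one | CC1=CC(C)(C)C=CC1=O | intermediate
6 | 3-(2-methyl-1,3-dioxolan-2-yl)propanoic acid | CC1(CCC(=O)O)OCCO1 | starting material
7 | (5S)-2,4,4-trimethyl-5-[2-(2-methyl-1,3-dioxolan-2-yl)ethyl]cyclohex-2-en-1-one | O=C1C[C@H](CCC2(C)OCCO2)C(C)(C)C=C1C | intermediate
8 | (3S)-4,4,6-trimethyl-3-[2-(2-methyl-1,3-dioxolan-2-yl)ethyl]-1-(trimethylsilyloxy)cyclohexa-1,5-diene | C[Si](C)(C)OC1=C[C@H](CCC2(C)OCCO2)C(C)(C)C=C1C | intermediate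
9 | (5S)-2,4,4-trimethyl-5-[2-(2-methyl-1,3-dioxolan-2-yl)ethyl]-1-(trimethylsilyloxy)bicyclo[4.1.0]hept-2-ene, cyclopropane anti to the C5 chain | C[Si](C)(C)O[C@]12C[C@H]1[C@H](CCC1(C)OCCO1)C(C)(C)C=C2C | intermediate
10 | 6-chloro-2,4,4-trimethyl-5-[2-(2-methyl-1,3-dioxolan-2-yl)ethyl]cyclohept-2-en-1-one (C5 as in 7; C6 epimers) | O=C1CC(Cl)[C@H](CCC2(C)OCCO2)C(C)(C)C=C1C | intermediate (not isolated)
11 | (5S)-2,4,4-trimethyl-5-[2-(2-methyl-1,3-dioxolan-2-yl)ethyl]cyclohepta-2,6-dien-1-one | O=C1C=C[C@H](CCC2(C)OCCO2)C(C)(C)C=C1C | intermediate (not isolated)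
12 | (5S)-2,4,4-trimethyl-5-(3-oxobutyl)cyclohepta-2,6-dien-1-one | O=C1C=C[C@H](CCC(C)=O)C(C)(C)C=C1C | intermediate
13 | (3S,3aS,8aS)-3-hydroxy-3,6,8,8-tetramethyl-2,3,3a,4,8,8a-hexahydroazulen-5(1H)-one (cis-fused) | O=C1C[C@H]2[C@H](CC[C@]2(C)O)C(C)(C)C=C1C | intermediate
14 | (3S,3aS,5R,8aS)-3,6,8,8-tetramethyl-1,2,3,3a,4,5,8,8a-octahydroazulene-3,5-diol | O[C@@H]1C[C@H]2[C@H](CC[C@]2(C)O)C(C)(C)C=C1C | intermediate
15 | 5-O-vinyl ether of 14 | C=CO[C@@H]1C[C@H]2[C@H](CC[C@]2(C)O)C(C)(C)C=C1C | intermediate (not isolated)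
16 | 2-[(3S,3aS,7R,8aS)-3-hydroxy-3,6,8,8-tetramethyl-1,2,3,3a,4,7,8,8a-octahydroazulen-7-yl]acetaldehyde (Az–CH2–CHO) | CC1=CC[C@H]2[C@H](CC[C@]2(C)O)C(C)(C)[C@@H]1CC=O | intermediate
17 | (5E)-geranylacetone [(5E)-6,10-dimethylundeca-5,9-dien-2-one] | CC(=O)CC/C=C(\C)CCC=C(C)C | starting material
18 | (5S,6S,9S)-5,6:9,10-diepoxy-6,10-dimethylundecan-2-one | CC(=O)CC[C@@H]1O[C@@]1(C)CC[C@@H]1OC1(C)C | intermediate
19 | aldol adduct Az–CH2–CH(OH)–CH2–CO–Ep (carbinol epimers) | CC1=CC[C@H]2[C@H](CC[C@]2(C)O)C(C)(C)[C@@H]1CC(O)CC(=O)CC[C@@H]1O[C@@]1(C)CC[C@@H]1OC1(C)C | intermediate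
20 | methanesulfonate of 19 | CC1=CC[C@H]2[C@H](CC[C@]2(C)O)C(C)(C)[C@@H]1CC(OS(C)(=O)=O)CC(=O)CC[C@@H]1O[C@@]1(C)CC[C@@H]1OC1(C)C | intermediate (not isolated)
21 | (E)-enone Az–CH2–CH=CH–CO–Ep | CC1=CC[C@H]2[C@H](CC[C@]2(C)O)C(C)(C)[C@@H]1C/C=C/C(=O)CC[C@@H]1O[C@@]1(C)CC[C@@H]1OC1(C)C | intermediate
22 | (Z)-triethylsilyl enol ether Az–CH2–CH2–CH=C(OSiEt3)–Ep | CC1=CC[C@H]2[C@H](CC[C@]2(C)O)C(C)(C)[C@@H]1CC/C=C(\O[Si](CC)(CC)CC)CC[C@@H]1O[C@@]1(C)CC[C@@H]1OC1(C)C | intermediate
23 | tertiary O-trimethylsilyl ether of 22 | CC1=CC[C@H]2[C@H](CC[C@]2(C)O[Si](C)(C)C)C(C)(C)[C@@H]1CC/C=C(\O[Si](CC)(CC)CC)CC[C@@H]1O[C@@]1(C)CC[C@@H]1OC1(C)C | intermediate (not isolated)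
24 | (3S,5aS,6S,9aS)-6-[2-(AzSi)ethyl]-2,2,5a-trimethyl-3-(trimethylsilyloxy)octahydro-1-benzoxepin-7(2H)-one | CC1=CC[C@H]2[C@H](CC[C@]2(C)O[Si](C)(C)C)C(C)(C)[C@@H]1CC[C@H]1[C@]2(C)CC[C@H](O[Si](C)(C)C)C(C)(C)O[C@H]2CCC1=O | intermediate
25 | bis(trimethylsilyl) ether of 26 (ring A secondary O and ring D tertiary O) | CC1=CC[C@H]2[C@H](CC[C@]2(C)O[Si](C)(C)C)C(C)(C)[C@@H]1CC[C@H]1[C@]2(C)CC[C@H](O[Si](C)(C)C)C(C)(C)O[C@H]2CC[C@@]1(C)O | intermediate (not isolated)
26 | (3S,5aS,6S,7R,9aS)-6-[2-(Az)ethyl]-2,2,5a,7-tetramethyldecahydro-1-benzoxepine-3,7-diol | CC1=CC[C@H]2[C@H](CC[C@]2(C)O)C(C)(C)[C@@H]1CC[C@H]1[C@]2(C)CC[C@H](O)C(C)(C)O[C@H]2CC[C@@]1(C)O | intermediate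
27 | (5aS,6S,7R,9aS)-7-hydroxy-6-[2-(Az)ethyl]-2,2,5a,7-tetramethyloctahydro-1-benzoxepin-3(2H)-one | CC1=CC[C@H]2[C@H](CC[C@]2(C)O)C(C)(C)[C@@H]1CC[C@H]1[C@]2(C)CCC(=O)C(C)(C)O[C@H]2CC[C@@]1(C)O | target

## Step count and risks

Total: 16 steps. Longest linear sequence: 15 steps (steps 1–9, then 11–16); step 10 is the one-step side branch.

The three steps most likely to fail:

**Step 3 (the proposed new reaction).** The risks are iminium formation with a hindered cross-conjugated dienone, arm selectivity and enantioselectivity. The fallback uses known chemistry and sets out from 5: copper-catalysed asymmetric conjugate addition of a Grignard reagent to a cyclic enone. The reagent is [2-(2-methyl-1,3-dioxolan-2-yl)ethyl]magnesium bromide F1, made from the commercial bromide and magnesium. With CuBr·SMe2 and a ferrocenyl diphosphine of the JosiPhos type in t-BuOMe at −78 °C, and trapping of the magnesium enolate with chlorotrimethylsilane, it gives the silyl dienol ether directly. The route is rejoined at 8, one step shorter.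

**Step 6 (ring expansion).** FeCl3 may attack the vinylcyclopropane or the ketal in other ways. The fallback sets out from 7: one-carbon homologation of the ketone with trimethylsilyldiazomethane and AlMe3, in which the sp3 α-carbon migrates (C-silyl group removed with K2CO3 in MeOH), gives the homologated cycloheptenone ketal F2. Dehydrogenation with IBX (DMSO, 70 °C) can only occur on the saturated side and gives 11, where the route is rejoined; hydrolysis as in step 6 then gives 12.

**Step 7 (reductive cyclisation).** SmI2 may instead reduce the dienone by simple conjugate reduction or give a reductive aldol product. The fallback sets out from 7 and builds ring D on the six-membered ring before expanding it: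
- aqueous HCl, then KOH in MeOH (ketal cleavage and intramolecular aldol condensation) gives the bicyclic dienone F3;
- dimethyldioxirane epoxidises the tetrasubstituted double bond from the face of the angular hydrogen to the epoxy ketone F4;
- SmI2 (THF–MeOH, −90 °C) cleaves the Cα–O bond and gives the cis-fused β-hydroxy ketone F5;
- trimethylsilyldiazomethane and AlMe3 insert CH2 between the carbonyl and the ring-fusion carbon with retention.

This gives 13, where the route is rejoined.

Further compounds
F1 | step 3 | [2-(2-methyl-1,3-dioxolan-2-yl)ethyl]magnesium bromide | CC1(CC[Mg]Br)OCCO1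
F2 | step 6 | 2,4,4-trimethyl-5-[2-(2-methyl-1,3-dioxolan-2-yl)ethyl]cyclohept-2-en-1-one (C5 configuration as in 7) | O=C1CC[C@H](CCC2(C)OCCO2)C(C)(C)C=C1C
F3 | step 7 | (7aR)-3,5,7,7-tetramethyl-1,2,7,7a-tetrahydro-4H-inden-4-one | O=C1C(C)=CC(C)(C)[C@H]2CCC(C)=C12
F4 | step 7 | 3,3a-epoxide of F3, oxygen cis to H-7a | O=C1C(C)=CC(C)(C)[C@H]2CC[C@]3(C)O[C@]123
F5 | step 7 | (3S)-3-hydroxy-3,5,7,7-tetramethyl-1,2,3,3a,7,7a-hexahydro-4H-inden-4-one, cis-fused, 3-OH cis to H-3a and H-7a | O=C1C(C)=CC(C)(C)[C@H]2CC[C@](C)(O)[C@@H]12
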